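## The problem

CNP0141484.0 (35) is a 2,7-dihydroxy-5-methyl-1,4-naphthoquinone (quinone ring B, C1–C4; benzenoid ring A, C4a–C8a) whose C6 carries an aroyl group: the ketone carbon C9 joins C6 to C1' of a resorcinol ring C (hydroxyls on C2' and C4'), and C6' bears a methylene that ends at C6'' of a 4-hydroxy-2H-pyran-2-one (ring D, O1''–C6''). The molecule has no stereocentre, so the task is one of regiochemistry, steric crowding and functional-group tolerance only. Ring B needs its oxygen on C2, next to the C1 carbonyl on C8a, and hydrogen on C3, next to the C4 carbonyl on C4a, which lies peri to the C5 methyl group; any construction of the naphthoquinone must fix this orientation relative to ring A. C9 is a diaryl ketone with all four ortho positions substituted (C5 methyl, C7 oxygen, C2' oxygen, C6' methylene), so intermolecular additions to a C9 carbonyl are disfavoured. The hydroxyquinone does not tolerate carbanions, reductants or prolonged base, and the pyranone, a lactone and 1,3-dicarbonyl equivalent, is open to hydrogenation and oxidation. The methylene between rings C and D is doubly activated, and strong acid could condense it or the pyranone C5'' onto C9. The feature that opens the key step is that the four ring B carbons not shared with ring A correspond to a carbene carbon (C4), the two carbons of a terminal ynol ether (C3–H, C2–O) and carbon monoxide (C1). Since C5 already carries the methyl group, an aryl carbene attached through C4a has a single unsubstituted ortho position, C8a, at which the new ring can close.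

## Retrosynthesis

**Unmasking (35 ← 34 ← 33 ← 32).** The last cuts are the three benzyl–oxygen bonds at C7, C2' and C4' of 34. Before that come the O-ethyl bond at C2 and the O-acetyl bond at C4'' of 33, and the two O-methyl bonds at C1 and C4 of 32, whose removal by oxidation gives the quinone. Benzyl is chosen for every phenol so that one low-temperature Lewis-acid cleavage frees them without reduction (quinone, pyranone) and without strong protic acid. A methyl ether at C7 is avoided because the naphthoyl ring is twisted out of conjugation with C9 and could not be cleaved with chelation assistance. The quinone stays masked as a hydroquinone dimethyl ether until all carbanion chemistry is over. The pyranone hydroxyl is acetylated before the oxidation, and one hydroxide treatment then removes the acetyl group and the ethyl group together.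

**Ring D (32 ← 29 ← 25 + 26).** The O1''–C2'' bond is cut by the retro-reaction of an acylketene lactonisation, and the C5''–C6'' bond by a Claisen-type acylation of the dienolate of dioxinone 26 with acid 25. Attaching a ready-made pyranone would need a benzylic electrophile beside the hindered ketone. The dioxinone route instead uses the arylacetic acid that the preceding step delivers. The precursor loses a whole ring and five carbons. The forward reaction must acylate carbon of a dienolate with an acyl donor that has acidic α-hydrogens.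

**Ring C and the ketone (25 ← 24 ← 14 + 22).** Both bonds from ring C to its ortho substituents, C9–C1' and C6'–CH2, are cut at once, leading to β-keto ester 14 and aryne 23, which is released from silyl triflate 22. Against the addition of a ring C organometallic to a shielded C9 acyl group, this insertion attaches the nucleophile first at the unhindered methylene of 14 and then delivers the aryl anion to C9 intramolecularly. The C3 benzyloxy group of the aryne dictates the orientation. The forward reaction asks the aryl anion to add to a twisted, di-ortho-substituted ketone.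

**Side chain on C9 (14 ← 12 ← 11).** The C9–CH2 bond of 14 is cut back to acid 12 and ester 11. The C6–C9 bond is never made in the route, because it is already present in the starting benzoate. Only a hindered ester hydrolysis and one acylation are required.

**Ring B, the key cut (11 ← 10 ← 7 + 8).** C3–C4, C1–C2 and C1–C8a are cut, giving carbene complex 7, ethoxyacetylene 8 and a carbon monoxide ligand. Other annulations of ring B would have to distinguish C2 from C3 relative to a remote methyl group. Here the orientation follows from the connectivity: the carbene carbon is already attached to C4a beside C5, the alkyne CH carbon bonds to it, and the CO-derived carbon closes on the only free ortho position. The precursor is a monocyclic benzoate.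

**Carbene complex (7 ← 3 + 4; 3 ← 2 ← 1).** The C4–C4a bond is cut to the aryl bromide 3 and Cr(CO)6 4. Bromide 3 comes from bromination of 2 para to its ether oxygen, and 2 from benzylation of salicylate 1.

**Aryne precursor (22 ← 20 ← 16 ← 15).** The C–Si and O–S bonds are cut back through carbamate 20 and carbamate 16 to the symmetrical phenol 15. The carbamate directs silylation to a position that is equivalent on either side.

## Roads not taken

**Alternative 1:** This cuts both bonds to C9. The ring C aryl iodide 6-[(2-iodo-3,5-dimethoxyphenyl)methyl]-4-methoxy-2H-pyran-2-one A2 and the naphthyl pinacol boronate A3 would be joined with carbon monoxide in a carbonylative Suzuki coupling. The product would be the fully methylated ketone 6-{[3,5-dimethoxy-2-(3,5,6,8-tetramethoxy-1-methyl-2-naphthoyl)phenyl]methyl}-4-methoxy-2H-pyran-2-one A1, with C9 supplied from the gas phase.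
- Merits: it is the most convergent plan. Iodide A2 and boronate A3 are both complete before the union and no hindered ester has to be manipulated. In convergence it is better than the chosen route.
- Weak points: both partners are di-ortho-substituted, so the acylpalladium species from A2 must transmetalate with a crowded, electron-rich boronate. Direct biaryl coupling without carbonyl insertion and protodeboronation are the expected competitors.
- A3 still needs ring B with the correct orientation, plus borylation at C6 between a methyl and a methoxy group. The central regiochemical problem is therefore postponed, not solved.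
- A1 must finally lose five methyl ethers, including the pyranone ether, under forcing Lewis-acid conditions, next to an oxidative demethylation.
- What the chosen plan sets against it: it builds ring B with its orientation fixed by connectivity, carries the C6–C9 bond from the start, makes the one remaining bond to C9 intramolecularly, and ends with mild deprotection.

**Alternative 2:** This cuts C4a–C5 and C8–C8a. A Diels–Alder reaction of the quinone 2-bromo-5-methoxy-1,4-benzoquinone A5 with the aroyl silyloxydiene A6, followed by dehydrobromination, enolisation and air oxidation, would give 6-aroyl-7-hydroxy-2-methoxy-5-methyl-1,4-naphthoquinone with rings C and D as methyl ethers A4.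
- Merits: quinone A5 is small and brings the quinone oxidation level and the C2 oxygen from the beginning. The free C7 hydroxyl appears directly, and the bromine of A5 both steers the regiochemistry and serves as leaving group. In redox and protecting-group economy for rings A and B this road is better.
- Weak points: A6 is a cross-conjugated silyl dienol ether derived from an alkylidene 1,3-diketone. It must be made as one geometrical isomer while carrying the complete ring C and ring D unit on its internal carbon.
- The acyl group lowers the reactivity of A6, and its crowded aroyl group sits next to the terminus that must bond to the bromine-bearing carbon of A5.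
- A4 still carries four methyl ethers that must be cleaved in the presence of the quinone.
- What the chosen plan sets against it: robust small building blocks, a key step tried on a simple benzoate-derived complex where failure costs little, and no dependence on a fragile, late diene.

**Alternative 3:** This cuts O1''–C2'' and C1'–C6'. Heating the naphthyl pentaketo-dioxinone A8 would generate an acylketene by cycloreversion, which the enol oxygen on C6'' traps to form ring D. Mild base in the same flask would then close and aromatise ring C by aldol condensation, giving 6-{[3,5-dihydroxy-2-(3,5,6,8-tetramethoxy-1-methyl-2-naphthoyl)phenyl]methyl}-4-hydroxy-2H-pyran-2-one A7.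
- Merits: two rings form in one operation from an open chain, no aryne precursor is needed, and A7 emerges with rings C and D already unprotected. In step economy for rings C and D it is better than the seven steps spent here.
- Weak points: A8 has to be assembled by repeated acylation of polyanions with a hindered naphthoyl donor, and it is a mixture of enol tautomers.
- Besides the wanted C1'–C6' aldol, closure of the bridging methylene onto C2' and 4-pyranone formation from any 1,3,5-triketone segment of A8 are open.
- The naphthalene half must still be made, so ring B remains unsolved. A7 also keeps the C7 methyl ether, which would have to be cleaved without chelation assistance beside free phenols and the pyranone.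
- What the chosen plan sets against it: ring C is built by a single, regiochemically dictated insertion. Only the last idea of this alternative, the dioxinone-to-pyranone closure on a monoketone where no competing mode exists, is kept.

Key step: step 4

Assumption: ethoxyacetylene (as its solution in hexanes), methyl 2-hydroxy-6-methylbenzoate, 3,5-bis(benzyloxy)phenol and 2,2,6-trimethyl-4H-1,3-dioxin-4-one are taken as purchasable, and the quinone is handled as the 2-hydroxy-1,4-dione tautomer drawn.

## Route

Step 1
Reactants: 1 methyl 2-hydroxy-6-methylbenzoate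
Product: 2 methyl 2-(benzyloxy)-6-methylbenzoate
Conditions: BnBr, K2CO3, DMF, 60 °C
Reagents that add atoms: benzyl bromide, BrCc1ccccc1
Why: Williamson etherification of the phenol; benzyl is chosen so that the C7 oxygen can be freed at the end without chelation assistance.

Step 2
Reactants: 2 methyl 2-(benzyloxy)-6-methylbenzoate
Product: 3 methyl 6-(benzyloxy)-3-bromo-2-methylbenzoate
Conditions: NBS, MeCN, 0 °C → rt
Reagents that add atoms: N-bromosuccinimide, O=C1CCC(=O)N1Br
Why: Electrophilic aromatic bromination goes para to the ether oxygen, a position also ortho to the methyl group and meta to the ester; polar conditions avoid radical benzylic bromination.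

Step 3
Reactants: 3 methyl 6-(benzyloxy)-3-bromo-2-methylbenzoate; 4 hexacarbonylchromium
Product: 7 pentacarbonyl{[4-(benzyloxy)-3-(methoxycarbonyl)-2-methylphenyl](methoxy)methylidene}chromium, via aryllithium 5 (not isolated), via lithium acylchromate 6 (not isolated)
Conditions: t-BuLi (2 equiv), THF–Et2O, −100 °C; Cr(CO)6, −78 → 0 °C; then Me3OBF4, CH2Cl2, 0 °C
Reagents that add atoms: trimethyloxonium tetrafluoroborate, C[O+](C)C.F[B-](F)(F)F
Why: Fischer carbene synthesis: bromine–lithium exchange at −100 °C is faster than attack on the di-ortho-substituted ester, the aryllithium adds to a CO ligand, and the hard oxonium salt methylates the acylchromate on oxygen.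

Step 4
Reactants: 7 pentacarbonyl{[4-(benzyloxy)-3-(methoxycarbonyl)-2-methylphenyl](methoxy)methylidene}chromium; 8 ethoxyacetylene
Product: 10 methyl 3-(benzyloxy)-6-ethoxy-5-hydroxy-8-methoxy-1-methylnaphthalene-2-carboxylate, via tricarbonylchromium naphthol complex 9 (not isolated)
Conditions: ethoxyacetylene (2 equiv, hexanes solution), THF, 45 °C, sealed vessel, Ar; then air, rt
Reagents that add atoms: none
Why: Dötz benzannulation, the three-component union of an aryl(alkoxy)carbene chromium complex, an alkyne and one CO ligand. After thermal loss of a cis CO ligand from 7 the alkyne coordinates and inserts into the Cr=C bond so that its CH carbon bonds to the carbene carbon (C3–C4) and the ethoxy-bearing carbon becomes the new carbene centre (C2); migration of CO onto this carbon (C1–C2) gives a chromium-bound vinylketene. The ketene closes ring B by 6π-electrocyclisation onto the aryl ortho carbon (C1–C8a), and tautomerisation gives the naphthol as its Cr(CO)3 complex 9, from which air removes the metal. The closest known reaction type is the benzannulation of aryl(methoxy)carbene complexes with terminal alkynes, where the substituted alkyne carbon ends next to the new phenol; an ynol ether is a rare partner but is polarised in the same sense (nucleophilic CH carbon, electrophilic carbene carbon), as in the known insertions of ynamines. Two selectivities are needed: the alkyne orientation, which size (ethoxy against hydrogen) and polarity secure together, and the site of closure, which is unambiguous because the C5 methyl group occupies the other ortho position. No stereocentre is formed. Because the ethoxy group stabilises the intermediate carbene, CO insertion may be slower than with alkyl alkynes, so an ether solvent, moderate heat and excess alkyne are used, and the air-sensitive naphthol is methylated at once in step 5.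

Step 5
Reactants: 10 methyl 3-(benzyloxy)-6-ethoxy-5-hydroxy-8-methoxy-1-methylnaphthalene-2-carboxylate
Product: 11 methyl 3-(benzyloxy)-6-ethoxy-5,8-dimethoxy-1-methylnaphthalene-2-carboxylate
Conditions: MeI, K2CO3, DMF, rt
Reagents that add atoms: iodomethane, CI
Why: Williamson methylation of the naphthol turns the oxidation-prone 4-methoxy-1-naphthol into a stable hydroquinone dimethyl ether that serves as the masked quinone; carbonate does not touch the hindered ester.

Step 6
Reactants: 11 methyl 3-(benzyloxy)-6-ethoxy-5,8-dimethoxy-1-methylnaphthalene-2-carboxylate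
Product: 12 3-(benzyloxy)-6-ethoxy-5,8-dimethoxy-1-methylnaphthalene-2-carboxylic acid
Conditions: KOH, DMSO–H2O, 90 °C; then aq. HCl
Reagents that add atoms: potassium hydroxide, [K+].[OH-]
Why: Saponification of a di-ortho-substituted methyl ester needs poorly solvated hydroxide and heat; every other group in 11 is an ether and is inert.

Step 7
Reactants: 12 3-(benzyloxy)-6-ethoxy-5,8-dimethoxy-1-methylnaphthalene-2-carboxylic acid
Product: 14 methyl 3-[3-(benzyloxy)-6-ethoxy-5,8-dimethoxy-1-methylnaphthalen-2-yl]-3-oxopropanoate, via acid chloride 13 (not isolated)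
Conditions: 1-chloro-N,N,2-trimethylprop-1-en-1-amine, CH2Cl2, 0 °C → rt; then KO2CCH2CO2Me, MgCl2, Et3N, MeCN, 0 °C → rt; aq. HCl
Reagents that add atoms: potassium methyl malonate, COC(=O)CC(=O)[O-].[K+]
Why: The neutral α-chloroenamine makes the acid chloride without acid or Vilsmeier-type formylation of the electron-rich ring; C-acylation of the magnesium enolate of the malonate half-ester and decarboxylation on work-up is the standard β-keto ester synthesis and tolerates hindered aroyl chlorides.

Step 8
Reactants: 15 3,5-bis(benzyloxy)phenol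
Product: 16 3,5-bis(benzyloxy)phenyl propan-2-ylcarbamate
Conditions: i-PrNCO, Et3N (cat.), CH2Cl2, rt
Reagents that add atoms: isopropyl isocyanate, CC(C)N=C=O
Why: Base-catalysed addition of the phenol to the isocyanate installs a directing group that can later be removed under mild base.

Step 9
Reactants: 16 3,5-bis(benzyloxy)phenyl propan-2-ylcarbamate
Product: 20 3,5-bis(benzyloxy)-2-(trimethylsilyl)phenyl propan-2-ylcarbamate, via N-silyl carbamate 17 (not isolated), via ortho-lithiated carbamate 18 (not isolated), via N-silyl C-silyl carbamate 19 (not isolated)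
Conditions: TBSOTf, TMEDA, Et2O, 0 °C → rt; n-BuLi, TMEDA, −78 °C; TMSCl, −78 °C → rt; aq. NaHSO4
Reagents that add atoms: chlorotrimethylsilane, C[Si](C)(C)Cl
Why: Directed ortho-metalation of the O-aryl carbamate after in situ N-silylation; the two ortho positions are equivalent and each is also activated by a benzyloxy group, so lithiation there should outrun benzylic deprotonation, and the N–Si bond is cleaved on acidic work-up.

Step 10
Reactants: 20 3,5-bis(benzyloxy)-2-(trimethylsilyl)phenyl propan-2-ylcarbamate
Product: 22 3,5-bis(benzyloxy)-2-(trimethylsilyl)phenyl trifluoromethanesulfonate, via silylphenol 21 (not isolated)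
Conditions: DBU, Et2NH, MeCN, 40 °C; then PhNTf2, rt
Reagents that add atoms: N-phenylbis(trifluoromethanesulfonimide), O=S(=O)(N(c1ccccc1)S(=O)(=O)C(F)(F)F)C(F)(F)F
Why: Base-induced E1cB cleavage of the N-monosubstituted carbamate (the isocyanate is trapped by diethylamine) and triflation of the phenoxide in the same flask is the established route to ortho-silylaryl triflates.

Step 11
Reactants: 14 methyl 3-[3-(benzyloxy)-6-ethoxy-5,8-dimethoxy-1-methylnaphthalen-2-yl]-3-oxopropanoate; 22 3,5-bis(benzyloxy)-2-(trimethylsilyl)phenyl trifluoromethanesulfonate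
Product: 24 methyl {3,5-bis(benzyloxy)-2-[3-(benzyloxy)-6-ethoxy-5,8-dimethoxy-1-methylnaphthalene-2-carbonyl]phenyl}acetate, via aryne 23 (not isolated)
Conditions: CsF, MeCN, 80 °C
Reagents that add atoms: none
Why: Aryne acyl-alkylation (insertion of an aryne into the C–C bond of a β-keto ester): fluoride releases aryne 23, the enolate carbon of 14 adds to the aryne carbon remote from the C3 benzyloxy group, and the aryl anion formed next to that oxygen adds to C9 and the four-membered alkoxide fragments. This places C9 on C1' between the C2' oxygen and the new C6' methylene, the pattern of ring C.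

Step 12
Reactants: 24 methyl {3,5-bis(benzyloxy)-2-[3-(benzyloxy)-6-ethoxy-5,8-dimethoxy-1-methylnaphthalene-2-carbonyl]phenyl}acetate
Product: 25 {3,5-bis(benzyloxy)-2-[3-(benzyloxy)-6-ethoxy-5,8-dimethoxy-1-methylnaphthalene-2-carbonyl]phenyl}acetic acid
Conditions: LiOH, THF–MeOH–H2O, rt; then aq. HCl
Reagents that add atoms: lithium hydroxide, [Li+].[OH-]
Why: Saponification of an unhindered methyl arylacetate; the diaryl ketone has no α-hydrogen and is too shielded to be attacked.

Step 13
Reactants: 25 {3,5-bis(benzyloxy)-2-[3-(benzyloxy)-6-ethoxy-5,8-dimethoxy-1-methylnaphthalene-2-carbonyl]phenyl}acetic acid; 26 2,2,6-trimethyl-4H-1,3-dioxin-4-one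
Product: 29 6-(3-{3,5-bis(benzyloxy)-2-[3-(benzyloxy)-6-ethoxy-5,8-dimethoxy-1-methylnaphthalene-2-carbonyl]phenyl}-2-oxopropyl)-2,2-dimethyl-4H-1,3-dioxin-4-one, via lithium dienolate 27 (not isolated), via acyl imidazole 28 (not isolated)
Conditions: 1,1'-carbonyldiimidazole, THF, rt; then added to 26/LiN(SiMe3)2 (3.5 equiv), THF, −78 → −40 °C; aq. NH4Cl
Reagents that add atoms: none
Why: Claisen-type C-acylation of the vinylogous lithium dienolate of the dioxinone at its terminal carbon by a mild acyl imidazole (forms C5''–C6''); excess dienolate covers the acidic product and the imidazole N–H, and the low temperature limits enolisation of the acyl donor.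

Step 14
Reactants: 29 6-(3-{3,5-bis(benzyloxy)-2-[3-(benzyloxy)-6-ethoxy-5,8-dimethoxy-1-methylnaphthalene-2-carbonyl]phenyl}-2-oxopropyl)-2,2-dimethyl-4H-1,3-dioxin-4-one
Product: 32 6-({3,5-bis(benzyloxy)-2-[3-(benzyloxy)-6-ethoxy-5,8-dimethoxy-1-methylnaphthalene-2-carbonyl]phenyl}methyl)-2-oxo-2H-pyran-4-yl acetate, via acylketene 30 (not isolated), via hydroxypyranone 31 (not isolated)
Conditions: PhMe, 110 °C; then Ac2O, pyridine, CH2Cl2, 0 °C
Reagents that add atoms: acetic anhydride, CC(=O)OC(C)=O
Why: Retro-hetero-Diels–Alder loss of acetone gives an acylketene that the enol oxygen of the neighbouring ketone traps in a six-membered lactonisation (O1''–C2''), the standard dioxinone route to 6-substituted 4-hydroxy-2-pyranones. O-acetylation without a nucleophilic catalyst then removes the 1,3-dicarbonyl character that the cerium oxidant of step 15 could attack.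

Step 15
Reactants: 32 6-({3,5-bis(benzyloxy)-2-[3-(benzyloxy)-6-ethoxy-5,8-dimethoxy-1-methylnaphthalene-2-carbonyl]phenyl}methyl)-2-oxo-2H-pyran-4-yl acetate
Product: 33 6-({3,5-bis(benzyloxy)-2-[3-(benzyloxy)-6-ethoxy-1-methyl-5,8-dioxo-5,8-dihydronaphthalene-2-carbonyl]phenyl}methyl)-2-oxo-2H-pyran-4-yl acetate
Conditions: (NH4)2Ce(NO3)6 (2.5 equiv), MeCN–H2O, 0 °C
Reagents that add atoms: water, O
Why: Oxidative demethylation of a hydroquinone dimethyl ether by tetravalent cerium; the trialkoxynaphthalene is by far the most electron-rich arene, ring C being deactivated by the ketone. Any 4-methoxy-1,2-quinone isomer formed by loss of the ethyl group would give the same product in step 16.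

Step 16
Reactants: 33 6-({3,5-bis(benzyloxy)-2-[3-(benzyloxy)-6-ethoxy-1-methyl-5,8-dioxo-5,8-dihydronaphthalene-2-carbonyl]phenyl}methyl)-2-oxo-2H-pyran-4-yl acetate
Product: 34 6-({3,5-bis(benzyloxy)-2-[3-(benzyloxy)-6-hydroxy-1-methyl-5,8-dioxo-5,8-dihydronaphthalene-2-carbonyl]phenyl}methyl)-4-hydroxy-2H-pyran-2-one
Conditions: LiOH, THF–H2O, 0 °C → rt; then aq. HCl
Reagents that add atoms: lithium hydroxide, [Li+].[OH-]
Why: Hydroxide cleaves the enol acetate and displaces ethoxide from C2 of the alkoxyquinone by addition–elimination (vinylogous ester hydrolysis); the resulting pyranone and hydroxyquinone anions resist further attack.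

Step 17
Reactants: 34 6-({3,5-bis(benzyloxy)-2-[3-(benzyloxy)-6-hydroxy-1-methyl-5,8-dioxo-5,8-dihydronaphthalene-2-carbonyl]phenyl}methyl)-4-hydroxy-2H-pyran-2-one
Product: 35 6-{[3,5-dihydroxy-2-(3,6-dihydroxy-1-methyl-5,8-dioxo-5,8-dihydronaphthalene-2-carbonyl)phenyl]methyl}-4-hydroxy-2H-pyran-2-one (CNP0141484.0)
Conditions: BCl3, pentamethylbenzene, CH2Cl2, −78 °C; MeOH quench
Reagents that add atoms: none
Why: Lewis-acid cleavage of aryl benzyl ethers with a non-basic cation scavenger works at −78 °C without reduction, so quinone and pyranone are untouched, and the scavenger intercepts the benzyl cation before it can alkylate the resorcinol ring.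

## Compound list

1 | methyl 2-hydroxy-6-methylbenzoate | COC(=O)c1c(C)cccc1O | starting material
2 | methyl 2-(benzyloxy)-6-methylbenzoate | COC(=O)c1c(C)cccc1OCc1ccccc1 | intermediate
3 | methyl 6-(benzyloxy)-3-bromo-2-methylbenzoate | COC(=O)c1c(C)c(Br)ccc1OCc1ccccc1 | intermediate
4 | hexacarbonylchromium, Cr(CO)6 | O=C=[Cr](=C=O)(=C=O)(=C=O)(=C=O)=C=O | starting material
5 | methyl 6-(benzyloxy)-3-lithio-2-methylbenzoate | [Li]c1ccc(OCc2ccccc2)c(C(=O)OC)c1C | intermediate (not isolated)
6 | lithium pentacarbonyl[4-(benzyloxy)-3-(methoxycarbonyl)-2-methylbenzoyl]chromate | [Li+].[O-]C(=[Cr](=C=O)(=C=O)(=C=O)(=C=O)=C=O)c1ccc(OCc2ccccc2)c(C(=O)OC)c1C | intermediate (not isolated)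
7 | pentacarbonyl{[4-(benzyloxy)-3-(methoxycarbonyl)-2-methylphenyl](methoxy)methylidene}chromium | COC(=[Cr](=C=O)(=C=O)(=C=O)(=C=O)=C=O)c1ccc(OCc2ccccc2)c(C(=O)OC)c1C | intermediate
8 | ethoxyacetylene (ethoxyethyne) | C#COCC | starting material
9 | tricarbonyl[η6-(methyl 3-(benzyloxy)-6-ethoxy-5-hydroxy-8-methoxy-1-methylnaphthalene-2-carboxylate)]chromium, metal on the newly formed ring (arene and Cr(CO)3 fragment written as two parts) | COC(=O)c1c(C)c2c(OC)cc(OCC)c(O)c2cc1OCc1ccccc1.O=C=[Cr](=C=O)=C=O | intermediate (not isolated)
10 | methyl 3-(benzyloxy)-6-ethoxy-5-hydroxy-8-methoxy-1-methylnaphthalene-2-carboxylate | COC(=O)c1c(C)c2c(OC)cc(OCC)c(O)c2cc1OCc1ccccc1 | intermediate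
11 | methyl 3-(benzyloxy)-6-ethoxy-5,8-dimethoxy-1-methylnaphthalene-2-carboxylate | COC(=O)c1c(C)c2c(OC)cc(OCC)c(OC)c2cc1OCc1ccccc1 | intermediate
12 | 3-(benzyloxy)-6-ethoxy-5,8-dimethoxy-1-methylnaphthalene-2-carboxylic acid | OC(=O)c1c(C)c2c(OC)cc(OCC)c(OC)c2cc1OCc1ccccc1 | intermediate
13 | 3-(benzyloxy)-6-ethoxy-5,8-dimethoxy-1-methylnaphthalene-2-carbonyl chloride | ClC(=O)c1c(C)c2c(OC)cc(OCC)c(OC)c2cc1OCc1ccccc1 | intermediate (not isolated)
14 | methyl 3-[3-(benzyloxy)-6-ethoxy-5,8-dimethoxy-1-methylnaphthalen-2-yl]-3-oxopropanoate | COC(=O)CC(=O)c1c(C)c2c(OC)cc(OCC)c(OC)c2cc1OCc1ccccc1 | intermediate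
15 | 3,5-bis(benzyloxy)phenol | Oc1cc(OCc2ccccc2)cc(OCc2ccccc2)c1 | starting material
16 | 3,5-bis(benzyloxy)phenyl propan-2-ylcarbamate | CC(C)NC(=O)Oc1cc(OCc2ccccc2)cc(OCc2ccccc2)c1 | intermediate
17 | 3,5-bis(benzyloxy)phenyl [tert-butyl(dimethyl)silyl](propan-2-yl)carbamate | CC(C)N(C(=O)Oc1cc(OCc2ccccc2)cc(OCc2ccccc2)c1)[Si](C)(C)C(C)(C)C | intermediate (not isolated)
18 | 3,5-bis(benzyloxy)-2-lithiophenyl [tert-butyl(dimethyl)silyl](propan-2-yl)carbamate | CC(C)N(C(=O)Oc1cc(OCc2ccccc2)cc(OCc2ccccc2)c1[Li])[Si](C)(C)C(C)(C)C | intermediate (not isolated)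
19 | 3,5-bis(benzyloxy)-2-(trimethylsilyl)phenyl [tert-butyl(dimethyl)silyl](propan-2-yl)carbamate | CC(C)N(C(=O)Oc1cc(OCc2ccccc2)cc(OCc2ccccc2)c1[Si](C)(C)C)[Si](C)(C)C(C)(C)C | intermediate (not isolated)
20 | 3,5-bis(benzyloxy)-2-(trimethylsilyl)phenyl propan-2-ylcarbamate | CC(C)NC(=O)Oc1cc(OCc2ccccc2)cc(OCc2ccccc2)c1[Si](C)(C)C | intermediate
21 | 3,5-bis(benzyloxy)-2-(trimethylsilyl)phenol | Oc1cc(OCc2ccccc2)cc(OCc2ccccc2)c1[Si](C)(C)C | intermediate (not isolated)
22 | 3,5-bis(benzyloxy)-2-(trimethylsilyl)phenyl trifluoromethanesulfonate | FC(F)(F)S(=O)(=O)Oc1cc(OCc2ccccc2)cc(OCc2ccccc2)c1[Si](C)(C)C | intermediate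
23 | 3,5-bis(benzyloxy)benzyne (1,2-didehydro-3,5-bis(benzyloxy)benzene) | C1#CC(OCc2ccccc2)=CC(OCc2ccccc2)=C1 | intermediate (not isolated)
24 | methyl {3,5-bis(benzyloxy)-2-[3-(benzyloxy)-6-ethoxy-5,8-dimethoxy-1-methylnaphthalene-2-carbonyl]phenyl}acetate | COC(=O)Cc1cc(OCc2ccccc2)cc(OCc2ccccc2)c1C(=O)c1c(C)c2c(OC)cc(OCC)c(OC)c2cc1OCc1ccccc1 | intermediate
25 | {3,5-bis(benzyloxy)-2-[3-(benzyloxy)-6-ethoxy-5,8-dimethoxy-1-methylnaphthalene-2-carbonyl]phenyl}acetic acid | OC(=O)Cc1cc(OCc2ccccc2)cc(OCc2ccccc2)c1C(=O)c1c(C)c2c(OC)cc(OCC)c(OC)c2cc1OCc1ccccc1 | intermediate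
26 | 2,2,6-trimethyl-4H-1,3-dioxin-4-one | CC1=CC(=O)OC(C)(C)O1 | starting material
27 | lithium 2,2-dimethyl-6-methylidene-6H-1,3-dioxin-4-olate | [Li+].[O-]C1=CC(=C)OC(C)(C)O1 | intermediate (not isolated)
28 | 2-{3,5-bis(benzyloxy)-2-[3-(benzyloxy)-6-ethoxy-5,8-dimethoxy-1-methylnaphthalene-2-carbonyl]phenyl}-1-(1H-imidazol-1-yl)ethan-1-one | O=C(Cc1cc(OCc2ccccc2)cc(OCc2ccccc2)c1C(=O)c1c(C)c2c(OC)cc(OCC)c(OC)c2cc1OCc1ccccc1)n1ccnc1 | intermediate (not isolated)
29 | 6-(3-{3,5-bis(benzyloxy)-2-[3-(benzyloxy)-6-ethoxy-5,8-dimethoxy-1-methylnaphthalene-2-carbonyl]phenyl}-2-oxopropyl)-2,2-dimethyl-4H-1,3-dioxin-4-one | CC1(C)OC(CC(=O)Cc2cc(OCc3ccccc3)cc(OCc3ccccc3)c2C(=O)c2c(C)c3c(OC)cc(OCC)c(OC)c3cc2OCc2ccccc2)=CC(=O)O1 | intermediate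
30 | 6-{3,5-bis(benzyloxy)-2-[3-(benzyloxy)-6-ethoxy-5,8-dimethoxy-1-methylnaphthalene-2-carbonyl]phenyl}hex-1-ene-1,3,5-trione (acylketene) | O=C=CC(=O)CC(=O)Cc1cc(OCc2ccccc2)cc(OCc2ccccc2)c1C(=O)c1c(C)c2c(OC)cc(OCC)c(OC)c2cc1OCc1ccccc1 | intermediate (not isolated)
31 | 6-({3,5-bis(benzyloxy)-2-[3-(benzyloxy)-6-ethoxy-5,8-dimethoxy-1-methylnaphthalene-2-carbonyl]phenyl}methyl)-4-hydroxy-2H-pyran-2-one | O=c1cc(O)cc(Cc2cc(OCc3ccccc3)cc(OCc3ccccc3)c2C(=O)c2c(C)c3c(OC)cc(OCC)c(OC)c3cc2OCc2ccccc2)o1 | intermediate (not isolated)
32 | 6-({3,5-bis(benzyloxy)-2-[3-(benzyloxy)-6-ethoxy-5,8-dimethoxy-1-methylnaphthalene-2-carbonyl]phenyl}methyl)-2-oxo-2H-pyran-4-yl acetate | CC(=O)Oc1cc(Cc2cc(OCc3ccccc3)cc(OCc3ccccc3)c2C(=O)c2c(C)c3c(OC)cc(OCC)c(OC)c3cc2OCc2ccccc2)oc(=O)c1 | intermediate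
33 | 6-({3,5-bis(benzyloxy)-2-[3-(benzyloxy)-6-ethoxy-1-methyl-5,8-dioxo-5,8-dihydronaphthalene-2-carbonyl]phenyl}methyl)-2-oxo-2H-pyran-4-yl acetate | Cc1c(C(=O)c2c(OCc3ccccc3)cc(OCc3ccccc3)cc2Cc2cc(OC(C)=O)cc(=O)o2)c(OCc2ccccc2)cc2c1C(=O)C=C(OCC)C2=O | intermediate
34 | 6-({3,5-bis(benzyloxy)-2-[3-(benzyloxy)-6-hydroxy-1-methyl-5,8-dioxo-5,8-dihydronaphthalene-2-carbonyl]phenyl}methyl)-4-hydroxy-2H-pyran-2-one | Cc1c(C(=O)c2c(OCc3ccccc3)cc(OCc3ccccc3)cc2Cc2cc(O)cc(=O)o2)c(OCc2ccccc2)cc2c1C(=O)C=C(O)C2=O | intermediate
35 | 6-{[3,5-dihydroxy-2-(3,6-dihydroxy-1-methyl-5,8-dioxo-5,8-dihydronaphthalene-2-carbonyl)phenyl]methyl}-4-hydroxy-2H-pyran-2-one (CNP0141484.0) | Cc1c(C(=O)c2c(O)cc(O)cc2Cc2cc(O)cc(=O)o2)c(O)cc2c1C(=O)C=C(O)C2=O | target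

## Step count and risk

Total step count: 17. Longest linear sequence: 14 (steps 1–7 and 11–17); steps 8–10 are a three-step branch to 22.

**Step 4 (key step).** The sequence may stop after alkyne insertion, because the ethoxy-stabilised alkenylcarbene is reluctant to take up CO, much as the aminocarbenes formed from ynamines are. It may also be diverted to cyclobutenone or indene products, or the ynol ether may oligomerise. Fallback, a stepwise photochemical ring closure: starting from 7, the insertion is run at room temperature and the product pentacarbonyl{(2E)-3-[4-(benzyloxy)-3-(methoxycarbonyl)-2-methylphenyl]-1-ethoxy-3-methoxyprop-2-en-1-ylidene}chromium F1 is isolated. Irradiation of F1 with visible light under CO (1 atm) in THF drives the CO insertion photochemically to the chromium ketene, which undergoes the same 6π closure onto C8a; this is the known photochemical benzannulation of dienyl-type alkoxycarbene complexes to ortho-alkoxyphenols. The fallback returns to the route at 10.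

**Step 3.** While the mixture warms with the sparingly soluble Cr(CO)6, the aryllithium may be lost through proton transfer from the acidic benzylic methyl group beside the ester, or through attack on the ester. Fallback, the acylation route to alkoxycarbene complexes: starting from 3, hydroxycarbonylation (Pd(OAc)2, 1,1'-bis(diphenylphosphino)ferrocene, CO, Et3N, aqueous DMF) gives 4-(benzyloxy)-3-(methoxycarbonyl)-2-methylbenzoic acid F2. Oxalyl chloride converts it into methyl 6-(benzyloxy)-3-(chlorocarbonyl)-2-methylbenzoate F3. The dianion K2Cr(CO)5 (from Cr(CO)6 and C8K) is acylated by F3 to potassium pentacarbonyl[4-(benzyloxy)-3-(methoxycarbonyl)-2-methylbenzoyl]chromate F4, and Me3OBF4 methylates this to 7, where the route is rejoined. No organolithium meets the ester.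

**Step 11.** The aryl anion formed after the first C–C bond may be protonated before it can add to the twisted, di-ortho-substituted C9 ketone, which would stop at simple α-arylation of the β-keto ester. Fallback, a Friedel–Crafts acylation in place of the insertion: methyl [3,5-bis(benzyloxy)phenyl]acetate F5 is made from methyl (3,5-dihydroxyphenyl)acetate with BnBr and K2CO3. Starting from acid 12, activation with trifluoroacetic anhydride gives the mixed anhydride and the linear acylium ion, which hindered 2,6-disubstituted aroyl groups form readily. This acylates F5 at the position ortho to the side chain and para to a benzyloxy group, and returns to the route at 24. F5 is used in excess to outcompete self-acylation of the electron-rich naphthalene.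

**Step 13.** Proton transfer from the acidic methylene of the acyl imidazole to the dienolate may consume both partners, and O-acylation may compete. The polyanion of the product might also close onto C9 in an aldol fashion, although that ketone is shielded on both sides. Fallback, a base-free chain extension: starting from 25, 1-chloro-N,N,2-trimethylprop-1-en-1-amine gives {3,5-bis(benzyloxy)-2-[3-(benzyloxy)-6-ethoxy-5,8-dimethoxy-1-methylnaphthalene-2-carbonyl]phenyl}acetyl chloride F6. This acylates 1-methoxy-1,3-bis(trimethylsilyloxy)buta-1,3-diene at its terminal carbon (CH2Cl2, −78 °C → rt) to give methyl 6-{3,5-bis(benzyloxy)-2-[3-(benzyloxy)-6-ethoxy-5,8-dimethoxy-1-methylnaphthalene-2-carbonyl]phenyl}-3,5-dioxohexanoate F7. DBU in hot toluene cyclises F7 with loss of methanol to the hydroxypyranone 31, which is acetylated as in step 14.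

**Step 17.** Cleavage may be incomplete at the crowded C7 ether, the benzyl cation may alkylate ring C, or the Lewis acid may induce condensation of the pyranone onto C9. Fallback, hydrogenolysis: starting from 34, H2 over Pd/C in EtOAc removes the benzyl groups and reduces the quinone to 6-{[3,5-dihydroxy-2-(3,5,6,8-tetrahydroxy-1-methylnaphthalene-2-carbonyl)phenyl]methyl}-4-hydroxy-2H-pyran-2-one F8. Air reoxidises F8 on work-up to 35. The reaction would have to be stopped early to spare the pyranone C5''–C6'' double bond.

## Further compounds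

F1 | step 4 | pentacarbonyl{(2E)-3-[4-(benzyloxy)-3-(methoxycarbonyl)-2-methylphenyl]-1-ethoxy-3-methoxyprop-2-en-1-ylidene}chromium | CCOC(=[Cr](=C=O)(=C=O)(=C=O)(=C=O)=C=O)/C=C(/OC)c1ccc(OCc2ccccc2)c(C(=O)OC)c1C
F2 | step 3 | 4-(benzyloxy)-3-(methoxycarbonyl)-2-methylbenzoic acid | OC(=O)c1ccc(OCc2ccccc2)c(C(=O)OC)c1C
F3 | step 3 | methyl 6-(benzyloxy)-3-(chlorocarbonyl)-2-methylbenzoate | ClC(=O)c1ccc(OCc2ccccc2)c(C(=O)OC)c1C
F4 | step 3 | potassium pentacarbonyl[4-(benzyloxy)-3-(methoxycarbonyl)-2-methylbenzoyl]chromate | [K+].[O-]C(=[Cr](=C=O)(=C=O)(=C=O)(=C=O)=C=O)c1ccc(OCc2ccccc2)c(C(=O)OC)c1C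
F5 | step 11 | methyl [3,5-bis(benzyloxy)phenyl]acetate | COC(=O)Cc1cc(OCc2ccccc2)cc(OCc2ccccc2)c1
F6 | step 13 | {3,5-bis(benzyloxy)-2-[3-(benzyloxy)-6-ethoxy-5,8-dimethoxy-1-methylnaphthalene-2-carbonyl]phenyl}acetyl chloride | ClC(=O)Cc1cc(OCc2ccccc2)cc(OCc2ccccc2)c1C(=O)c1c(C)c2c(OC)cc(OCC)c(OC)c2cc1OCc1ccccc1
F7 | step 13 | methyl 6-{3,5-bis(benzyloxy)-2-[3-(benzyloxy)-6-ethoxy-5,8-dimethoxy-1-methylnaphthalene-2-carbonyl]phenyl}-3,5-dioxohexanoate | COC(=O)CC(=O)CC(=O)Cc1cc(OCc2ccccc2)cc(OCc2ccccc2)c1C(=O)c1c(C)c2c(OC)cc(OCC)c(OC)c2cc1OCc1ccccc1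
F8 | step 17 | 6-{[3,5-dihydroxy-2-(3,5,6,8-tetrahydroxy-1-methylnaphthalene-2-carbonyl)phenyl]methyl}-4-hydroxy-2H-pyran-2-one | Cc1c(C(=O)c2c(O)cc(O)cc2Cc2cc(O)cc(=O)o2)c(O)cc2c(O)c(O)cc(O)c12
A1 | alternative 1 | 6-{[3,5-dimethoxy-2-(3,5,6,8-tetramethoxy-1-methyl-2-naphthoyl)phenyl]methyl}-4-methoxy-2H-pyran-2-one | Cc1c(C(=O)c2c(OC)cc(OC)cc2Cc2cc(OC)cc(=O)o2)c(OC)cc2c(OC)c(OC)cc(OC)c12
A2 | alternative 1 | 6-[(2-iodo-3,5-dimethoxyphenyl)methyl]-4-methoxy-2H-pyran-2-one | COc1cc(OC)c(I)c(Cc2cc(OC)cc(=O)o2)c1
A3 | alternative 1 | 4,4,5,5-tetramethyl-2-(3,5,6,8-tetramethoxy-1-methylnaphthalen-2-yl)-1,3,2-dioxaborolane | Cc1c(B2OC(C)(C)C(C)(C)O2)c(OC)cc2c(OC)c(OC)cc(OC)c12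
A4 | alternative 2 | 6-{2,4-dimethoxy-6-[(4-methoxy-2-oxo-2H-pyran-6-yl)methyl]benzoyl}-7-hydroxy-2-methoxy-5-methyl-1,4-naphthoquinone | Cc1c(C(=O)c2c(OC)cc(OC)cc2Cc2cc(OC)cc(=O)o2)c(O)cc2c1C(=O)C=C(OC)C2=O
A5 | alternative 2 | 2-bromo-5-methoxy-1,4-benzoquinone | COC1=CC(=O)C(Br)=CC1=O
A6 | alternative 2 | (2Z)-2-[1-(tert-butyldimethylsilyloxy)ethenyl]-1-{2,4-dimethoxy-6-[(4-methoxy-2-oxo-2H-pyran-6-yl)methyl]phenyl}but-2-en-1-one | C/C=C(\C(=O)c1c(OC)cc(OC)cc1Cc1cc(OC)cc(=O)o1)C(=C)O[Si](C)(C)C(C)(C)C
A7 | alternative 3 | 6-{[3,5-dihydroxy-2-(3,5,6,8-tetramethoxy-1-methyl-2-naphthoyl)phenyl]methyl}-4-hydroxy-2H-pyran-2-one | Cc1c(C(=O)c2c(O)cc(O)cc2Cc2cc(O)cc(=O)o2)c(OC)cc2c(OC)c(OC)cc(OC)c12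
A8 | alternative 3 | 2,2-dimethyl-6-[2,4,6,8,10-pentaoxo-10-(3,5,6,8-tetramethoxy-1-methylnaphthalen-2-yl)decyl]-4H-1,3-dioxin-4-one | Cc1c(C(=O)CC(=O)CC(=O)CC(=O)CC(=O)CC2=CC(=O)OC(C)(C)O2)c(OC)cc2c(OC)c(OC)cc(OC)c12
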